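The plan rests on recognising the furan-2,5-dione ring as a masked alkyne: its tetrasubstituted C3=C4 bond, flanked by the carbonyl carbons C2 and C5, is a cis-dicarboxylated internal alkyne. A nickel-catalysed reductive double carboxylation with two CO2 molecules therefore forges both C(sp2)–C(=O) bonds and the whole anhydride in one operation from a linear 1,3-enyne triester that already carries both stereocentres and the Z-acrylate; since both alkyne carbons are carboxylated, regiochemistry is moot. The enyne is assembled by a Z-selective Horner–Wadsworth–Emmons union of an auxiliary-derived (R)-aldehyde with a D-glutamate-derived phosphonate, and acidolysis of three tert-butyl esters finishes the synthesis.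

Key step: step 12

Remark: the target is read as (3R,4Z,6R)-7-{4-[(1E)-but-1-en-1-yl]-2,5-dioxo-2,5-dihydrofuran-3-yl}-6-ethylhept-4-ene-1,3,4-tricarboxylic acid, in which C6 is cis to the carboxyl group on C4; compounds 4 and 11 are taken to be commercially available.

Remark: step 12 takes up two molecules of carbon dioxide, one entered as reactant 22 and the second as the atom-adding reagent; the two hydrogens of the diacid 23 come from the HCl quench, and ring closure to 24 releases water.

Step 1
Reactants: 1 but-1-yne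
Product: 3 (1E)-1-iodobut-1-ene, via butenylzirconocene chloride 2 (not isolated)
Conditions: Cp2Zr(H)Cl, THF, rt; then I2, 0 °C
Reagents that add atoms: iodine ([I][I])
Why: syn-hydrozirconation places zirconium on the terminal carbon and iodinolysis of the C–Zr bond proceeds with retention, so the E-iodide should result (hydrozirconation–iodination).

Step 2
Reactants: 4 (4S)-4-benzyl-3-butanoyl-1,3-oxazolidin-2-one; 5 3-bromoprop-1-yne
Product: 7 (4S)-4-benzyl-3-[(2R)-2-ethylpent-4-ynoyl]-1,3-oxazolidin-2-one, via sodium enolate 6 (not isolated)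
Conditions: NaN(SiMe3)2, THF, −78 °C; then 5, −78 → −40 °C
Reagents that add atoms: none
Why: Evans alkylation, in which the chelated sodium (Z)-enolate is attacked on the face opposite the benzyl group, sets the (2R) centre that becomes C6 of the target.

Step 3
Reactants: 7 (4S)-4-benzyl-3-[(2R)-2-ethylpent-4-ynoyl]-1,3-oxazolidin-2-one; 3 (1E)-1-iodobut-1-ene
Product: 8 (4S)-4-benzyl-3-[(2R,6E)-2-ethylnon-6-en-4-ynoyl]-1,3-oxazolidin-2-one
Conditions: PdCl2(PPh3)2 (cat.), CuI (cat.), Et3N, THF, rt
Reagents that add atoms: none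
Why: Sonogashira coupling of the terminal alkyne with the alkenyl iodide proceeds with retention of the E geometry and should leave the imide and its α-centre untouched.

Step 4
Reactants: 8 (4S)-4-benzyl-3-[(2R,6E)-2-ethylnon-6-en-4-ynoyl]-1,3-oxazolidin-2-one
Product: 9 (2R,6E)-2-ethylnon-6-en-4-yn-1-ol
Conditions: LiBH4, MeOH (1 equiv), Et2O, 0 °C
Reagents that add atoms: none
Why: reductive cleavage of the N-acyl oxazolidinone by borohydride should release the primary alcohol and the auxiliary without touching the enyne or the stereocentre.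

Step 5
Reactants: 9 (2R,6E)-2-ethylnon-6-en-4-yn-1-ol
Product: 10 (2R,6E)-2-ethylnon-6-en-4-ynal
Conditions: Dess–Martin periodinane, NaHCO3, CH2Cl2, 0 °C → rt
Reagents that add atoms: none
Why: Dess–Martin oxidation under buffered, non-basic conditions should give the α-branched aldehyde without epimerisation, and it is used at once.

Step 6
Reactants: 11 D-glutamic acid 5-tert-butyl ester
Product: 12 (2R)-5-tert-butoxy-2-hydroxy-5-oxopentanoic acid
Conditions: NaNO2, 0.5 M aq. H2SO4, 0 °C → rt
Reagents that add atoms: water (O)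
Why: diazotisation–hydrolysis of the α-amino acid proceeds with net retention (double inversion through the α-lactone formed by carboxylate participation), so the (R)-hydroxy acid should be obtained.

Step 7
Reactants: 12 (2R)-5-tert-butoxy-2-hydroxy-5-oxopentanoic acid
Product: 13 di-tert-butyl (2R)-2-hydroxypentanedioate
Conditions: O-tert-butyl-N,N'-diisopropylisourea, CH2Cl2, rt
Reagents that add atoms: O-tert-butyl-N,N'-diisopropylisourea (CC(C)NC(=NC(C)C)OC(C)(C)C)
Why: isourea-mediated tert-butyl esterification alkylates the carboxylic acid after proton transfer but should not touch the secondary alcohol.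

Step 8
Reactants: 13 di-tert-butyl (2R)-2-hydroxypentanedioate
Product: 14 di-tert-butyl (2R)-2-{[(trifluoromethyl)sulfonyl]oxy}pentanedioate
Conditions: Tf2O, 2,6-lutidine, CH2Cl2, −78 °C
Reagents that add atoms: trifluoromethanesulfonic anhydride (O=S(=O)(OS(=O)(=O)C(F)(F)F)C(F)(F)F)
Why: O-sulfonylation of the α-hydroxy ester at low temperature with a hindered pyridine base should give the α-triflyloxy ester with the C–O bond and configuration intact; it is used without delay.

Step 9
Reactants: 15 diphenyl phosphite; 16 tert-butyl bromoacetate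
Product: 17 tert-butyl 2-(diphenoxyphosphoryl)acetate
Conditions: Et3N, CH2Cl2, 0 °C → rt
Reagents that add atoms: none
Why: Michaelis–Becker-type P-alkylation of the diaryl phosphite by the bromoacetate under amine base should give the diaryl phosphonoacetate.

Step 10
Reactants: 17 tert-butyl 2-(diphenoxyphosphoryl)acetate; 14 di-tert-butyl (2R)-2-{[(trifluoromethyl)sulfonyl]oxy}pentanedioate
Product: 19 tri-tert-butyl (2S)-1-(diphenoxyphosphoryl)butane-1,2,4-tricarboxylate (both C1 epimers), via sodium phosphonoacetate 18 (not isolated)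
Conditions: NaH, THF, 0 °C; then 14, −78 °C → rt
Reagents that add atoms: none
Why: SN2 alkylation of the soft, doubly stabilised carbanion by the α-triflyloxy ester proceeds with inversion and so sets the centre that becomes C3 of the target (the C1 centre is lost in the next step).

Step 11
Reactants: 19 tri-tert-butyl (2S)-1-(diphenoxyphosphoryl)butane-1,2,4-tricarboxylate; 10 (2R,6E)-2-ethylnon-6-en-4-ynal
Product: 21 tri-tert-butyl (3R,4Z,6R,10E)-6-ethyltrideca-4,10-dien-8-yne-1,3,4-tricarboxylate, via sodium phosphonate carbanion 20 (not isolated)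
Conditions: NaH, THF, 0 °C; then 10, −78 → 0 °C
Reagents that add atoms: none
Why: Z-selective Horner–Wadsworth–Emmons olefination with a diaryl phosphonate, in which fast irreversible elimination from the kinetically favoured adduct places the aldehyde residue cis to the ester (4Z), while the stoichiometric, weakly basic carbanion should leave C3 and C6 intact.

Step 12
Reactants: 21 tri-tert-butyl (3R,4Z,6R,10E)-6-ethyltrideca-4,10-dien-8-yne-1,3,4-tricarboxylate; 22 carbon dioxide
Product: 24 tri-tert-butyl (3R,4Z,6R)-7-{4-[(1E)-but-1-en-1-yl]-2,5-dioxo-2,5-dihydrofuran-3-yl}-6-ethylhept-4-ene-1,3,4-tricarboxylate, via maleic diacid 23 (not isolated)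
Conditions: Ni(acac)2 (10 mol %), 2,2'-bipyridine (10 mol %), Zn powder, MgBr2, 3 Å molecular sieves, CO2 (1 atm), DMF, rt; then 1 M HCl, 0 °C
Reagents that add atoms: carbon dioxide (O=C=O)
Why: Zinc reduces divalent nickel to a zerovalent nickel–bipyridine species that couples the alkyne of 21 with a first CO2 by oxidative cyclisation to a five-membered oxanickelacyclopentenone; one-electron reduction by zinc and MgBr2-assisted insertion of a second CO2 into the Ni–C(sp2) bond give the cis-dicarboxylate, which the HCl quench protonates to the diacid 23, and 23 closes to the anhydride with loss of water. The closest known reaction type is the nickel-catalysed reductive double carboxylation of internal alkynes with CO2 to maleic anhydrides. The nickelacycle closes by oxidative cyclisation across the alkyne and CO2, and the furan-2,5-dione ring closes by 5-exo-trig O-acylation within the (Z)-diacid 23. No stereocentre is created; the cis relationship of the two carboxyl carbons follows from syn addition through the metallacycle, and regiochemistry is irrelevant because both alkyne carbons end up carboxylated. The step needs chemoselectivity for the alkyne over the conjugated E-alkene and the trisubstituted acrylate, which the stronger binding of an alkyne to low-valent nickel and the hindered environment of the enoate should secure, and the neutral, base-free medium should preserve C3, C6 and the 4Z geometry.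

Step 13
Reactants: 24 tri-tert-butyl (3R,4Z,6R)-7-{4-[(1E)-but-1-en-1-yl]-2,5-dioxo-2,5-dihydrofuran-3-yl}-6-ethylhept-4-ene-1,3,4-tricarboxylate
Product: 25 (3R,4Z,6R)-7-{4-[(1E)-but-1-en-1-yl]-2,5-dioxo-2,5-dihydrofuran-3-yl}-6-ethylhept-4-ene-1,3,4-tricarboxylic acid
Conditions: CF3CO2H/CH2Cl2 (1:1), 0 °C → rt
Reagents that add atoms: none
Why: acidolysis of the three tert-butyl esters with loss of isobutene is non-basic, so it should neither open the anhydride nor epimerise C3 or isomerise the Z-alkene.

Compound list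
1 | but-1-yne | CCC#C | starting material
2 | chlorobis(cyclopentadienyl)[(1E)-but-1-en-1-yl]zirconium | CC/C=C/[Zr](Cl)(C1C=CC=C1)C1C=CC=C1 | intermediate
3 | (1E)-1-iodobut-1-ene | CC/C=C/I | intermediate
4 | (4S)-4-benzyl-3-butanoyl-1,3-oxazolidin-2-one | CCCC(=O)N1[C@@H](Cc2ccccc2)COC1=O | starting material
5 | 3-bromoprop-1-yne (propargyl bromide) | C#CCBr | starting material
6 | sodium (Z)-enolate of 4 | CC/C=C(\[O-])N1[C@@H](Cc2ccccc2)COC1=O.[Na+] | intermediate
7 | (4S)-4-benzyl-3-[(2R)-2-ethylpent-4-ynoyl]-1,3-oxazolidin-2-one | C#CC[C@@H](CC)C(=O)N1[C@@H](Cc2ccccc2)COC1=O | intermediate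
8 | (4S)-4-benzyl-3-[(2R,6E)-2-ethylnon-6-en-4-ynoyl]-1,3-oxazolidin-2-one | CC/C=C/C#CC[C@@H](CC)C(=O)N1[C@@H](Cc2ccccc2)COC1=O | intermediate
9 | (2R,6E)-2-ethylnon-6-en-4-yn-1-ol | CC/C=C/C#CC[C@@H](CC)CO | intermediate
10 | (2R,6E)-2-ethylnon-6-en-4-ynal | CC/C=C/C#CC[C@@H](CC)C=O | intermediate
11 | D-glutamic acid 5-tert-butyl ester | N[C@H](CCC(=O)OC(C)(C)C)C(=O)O | starting material
12 | (2R)-5-tert-butoxy-2-hydroxy-5-oxopentanoic acid | O[C@H](CCC(=O)OC(C)(C)C)C(=O)O | intermediate
13 | di-tert-butyl (2R)-2-hydroxypentanedioate | O[C@H](CCC(=O)OC(C)(C)C)C(=O)OC(C)(C)C | intermediate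
14 | di-tert-butyl (2R)-2-{[(trifluoromethyl)sulfonyl]oxy}pentanedioate | FC(F)(F)S(=O)(=O)O[C@H](CCC(=O)OC(C)(C)C)C(=O)OC(C)(C)C | intermediate
15 | diphenyl phosphite | O=[PH](Oc1ccccc1)Oc1ccccc1 | starting material
16 | tert-butyl bromoacetate | CC(C)(C)OC(=O)CBr | starting material
17 | tert-butyl 2-(diphenoxyphosphoryl)acetate | CC(C)(C)OC(=O)CP(=O)(Oc1ccccc1)Oc1ccccc1 | intermediate
18 | sodium salt (carbanion) of 17 | CC(C)(C)OC(=O)[CH-]P(=O)(Oc1ccccc1)Oc1ccccc1.[Na+] | intermediate
19 | tri-tert-butyl (2S)-1-(diphenoxyphosphoryl)butane-1,2,4-tricarboxylate (both C1 epimers) | CC(C)(C)OC(=O)C(P(=O)(Oc1ccccc1)Oc1ccccc1)[C@@H](CCC(=O)OC(C)(C)C)C(=O)OC(C)(C)C | intermediate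
20 | sodium salt (C1 carbanion) of 19 | CC(C)(C)OC(=O)[C-](P(=O)(Oc1ccccc1)Oc1ccccc1)[C@@H](CCC(=O)OC(C)(C)C)C(=O)OC(C)(C)C.[Na+] | intermediate
21 | tri-tert-butyl (3R,4Z,6R,10E)-6-ethyltrideca-4,10-dien-8-yne-1,3,4-tricarboxylate | CC/C=C/C#CC[C@H](/C=C(\C(=O)OC(C)(C)C)[C@@H](CCC(=O)OC(C)(C)C)C(=O)OC(C)(C)C)CC | intermediate
22 | carbon dioxide | O=C=O | starting material
23 | tri-tert-butyl (3R,4Z,6R,8Z,10E)-8,9-dicarboxy-6-ethyltrideca-4,8,10-triene-1,3,4-tricarboxylate (maleic diacid) | CC/C=C/C(/C(=O)O)=C(/C(=O)O)C[C@H](/C=C(\C(=O)OC(C)(C)C)[C@@H](CCC(=O)OC(C)(C)C)C(=O)OC(C)(C)C)CC | intermediate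
24 | tri-tert-butyl (3R,4Z,6R)-7-{4-[(1E)-but-1-en-1-yl]-2,5-dioxo-2,5-dihydrofuran-3-yl}-6-ethylhept-4-ene-1,3,4-tricarboxylate | CC/C=C/C1=C(C[C@H](/C=C(\C(=O)OC(C)(C)C)[C@@H](CCC(=O)OC(C)(C)C)C(=O)OC(C)(C)C)CC)C(=O)OC1=O | intermediate
25 | (3R,4Z,6R)-7-{4-[(1E)-but-1-en-1-yl]-2,5-dioxo-2,5-dihydrofuran-3-yl}-6-ethylhept-4-ene-1,3,4-tricarboxylic acid | CC/C=C/C1=C(C[C@H](/C=C(\C(=O)O)[C@@H](CCC(=O)O)C(=O)O)CC)C(=O)OC1=O | target

Total step count: 13 steps. Longest linear sequence: 7 steps (for example 11 → 12 → 13 → 14 → 19 → 21 → 24 → 25).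

Steps most likely to fail

Step 12 (double carboxylation). The enyne may oligomerise or cyclotrimerise at low-valent nickel, carboxylation may run in a 1,4-sense across the enyne through an η3-butadienyl nickel species, or the sequence may stop after the first CO2 insertion (net hydrocarboxylation). The fallback sets out from 21 and comes back at 25, skipping 24. Palladium-catalysed oxidative bis-alkoxycarbonylation of the alkyne (Pd(OCOCF3)2, a bis(aryl)acenaphthenequinone diimine ligand, p-benzoquinone, TsOH (cat.), 4-methoxybenzyl alcohol, CO 4 bar, THF, rt) should add two ester groups syn across the triple bond. This gives tri-tert-butyl (3R,4Z,6R,8Z,10E)-6-ethyl-8,9-bis{[(4-methoxybenzyl)oxy]carbonyl}trideca-4,8,10-triene-1,3,4-tricarboxylate F1. Treatment of F1 with CF3CO2H and anisole in CH2Cl2 should remove the two 4-methoxybenzyl and the three tert-butyl esters together, and the dialkylmaleic acid so formed closes spontaneously to the anhydride 25.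

Step 11 (Z-selective olefination). Addition of the hindered, α-branched carbanion 20 to the α-branched aldehyde may be slow, the Z/E selectivity may erode, or base may epimerise C3 of the product or C2 of the aldehyde. The fallback sets out from 14 and 10 and comes back at 21; it replaces the olefination by a stereospecific syn-aldol and syn-dehydration pair. Displacement of the triflate of 14, with inversion, by the sodium salt of 2,2-dimethyl-1,3-dioxane-4,6-dione (from NaH, DMF, 0 °C) should give di-tert-butyl (2R)-2-(2,2-dimethyl-4,6-dioxo-1,3-dioxan-5-yl)pentanedioate F2. Heating F2 with thiophenol (toluene, 100 °C; ring opening, loss of acetone and CO2) should give di-tert-butyl (2R)-2-[2-oxo-2-(phenylsulfanyl)ethyl]pentanedioate F3. Soft enolisation of the thioester alone (9-BBN triflate, iPr2NEt, CH2Cl2, −78 °C) and addition to 10 should give the 2,3-syn aldol di-tert-butyl (2R)-2-[(4R,8E)-4-ethyl-3-hydroxy-1-oxo-1-(phenylsulfanyl)undec-8-en-6-yn-2-yl]pentanedioate F4, and both syn isomers converge in what follows. syn-Dehydration of F4 (DCC, CuCl (cat.), toluene, 80 °C) should give di-tert-butyl (2R)-2-[(2Z,4R,8E)-4-ethyl-1-oxo-1-(phenylsulfanyl)undeca-2,8-dien-6-yn-2-yl]pentanedioate F5, because a syn aldol and a syn elimination together place C4 cis to the carbonyl group. Silver-assisted transesterification of F5 (AgOCOCF3, t-BuOH, THF, rt) should then give 21.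

Step 10 (alkylation by the secondary triflate). E2 elimination of triflic acid to the glutaconate, intramolecular displacement by the γ-ester carbonyl (lactone formation with loss of isobutene) or partial loss of configuration may compete with substitution. The fallback sets out from 13 and comes back at 19, avoiding the triflate 14 altogether. A Mitsunobu-type C-alkylation of 17 with the alcohol 13, mediated by (cyanomethylene)tributylphosphorane (toluene, 100 °C), should form the same C–C bond with inversion through the alkoxyphosphonium ion under neutral conditions.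

Further compounds
F1 | step 12 | tri-tert-butyl (3R,4Z,6R,8Z,10E)-6-ethyl-8,9-bis{[(4-methoxybenzyl)oxy]carbonyl}trideca-4,8,10-triene-1,3,4-tricarboxylate | CC/C=C/C(/C(=O)OCc1ccc(OC)cc1)=C(/C(=O)OCc1ccc(OC)cc1)C[C@H](/C=C(\C(=O)OC(C)(C)C)[C@@H](CCC(=O)OC(C)(C)C)C(=O)OC(C)(C)C)CC
F2 | step 11 | di-tert-butyl (2R)-2-(2,2-dimethyl-4,6-dioxo-1,3-dioxan-5-yl)pentanedioate | CC1(C)OC(=O)C(C(=O)O1)[C@@H](CCC(=O)OC(C)(C)C)C(=O)OC(C)(C)C
F3 | step 11 | di-tert-butyl (2R)-2-[2-oxo-2-(phenylsulfanyl)ethyl]pentanedioate | O=C(C[C@@H](CCC(=O)OC(C)(C)C)C(=O)OC(C)(C)C)Sc1ccccc1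
F4 | step 11 | di-tert-butyl (2R)-2-[(4R,8E)-4-ethyl-3-hydroxy-1-oxo-1-(phenylsulfanyl)undec-8-en-6-yn-2-yl]pentanedioate (2,3-syn in the side chain, both syn isomers) | O=C(Sc1ccccc1)C([C@@H](CCC(=O)OC(C)(C)C)C(=O)OC(C)(C)C)C(O)[C@H](CC)CC#C/C=C/CC
F5 | step 11 | di-tert-butyl (2R)-2-[(2Z,4R,8E)-4-ethyl-1-oxo-1-(phenylsulfanyl)undeca-2,8-dien-6-yn-2-yl]pentanedioate | O=C(Sc1ccccc1)/C(=C\[C@H](CC)CC#C/C=C/CC)[C@@H](CCC(=O)OC(C)(C)C)C(=O)OC(C)(C)C
F0 | step 10 | none | none
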